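1. The target costs one substrate per molecule, through the second chain carrier, and the rest of the lost substrate I counted as capped initiator, one per radical. The first chain carrier either meets coupling partner, giving target and carrying on, or meets transfer agent, giving side product and an idle radical, which ends the chain.

| flask | substrate | coupling partner | transfer agent | initiator | remark | time |
|---|---|---|---|---|---|---|
| violet | 0.034 M | 0.090 M | 0.050 M | 5.5 mM | run made earlier |  |
| amber | 0.050 M | 0.090 M | 0.050 M | 11 mM | run made earlier |  |
| larch | 0.050 M | 0.0900 M | 0.0500 M | 5.5 mM |  | 2.5 h |
| alder | 0.050 M | 0.140 M | 0.0500 M | 5.5 mM |  | 2.5 h |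

| run | time / min | substrate / % | target / % |
|---|---|---|---|
| violet | 20.0 | 76.8 | 11.1 |
| violet | 40.0 | 63.7 | 19.0 |
| violet | 50.0 | 56.9 | 22.7 |
| violet | 80.0 | 44.5 | 29.8 |
| violet | 90.0 | 42.7 | 30.6 |
| amber | 8.00 | 86.5 | 7.1 |
| amber | 15.0 | 76.0 | 11.6 |
| amber | 25.0 | 64.1 | 19.7 |
| amber | 50.0 | 41.1 | 32.7 |
| amber | 90.0 | 20.2 | 43.9 |

(readings scatter by 0.5 percentage points)

* part of the substrate that has reacted at the end, larch
* part of the substrate that has reacted at the end, alder
* what raising the concentration of coupling partner from its lowest to its highest value here does to the part of the substrate that has reacted (changes below 5 percentage points count as none) (it falls / no change / it rises)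

- by-product is meant together with its idle adduct and crystals
- solid, in amounts per volume of the solution: crystals
- steps that have been proposed: coupling partner + first chain carrier -> target + second chain carrier; 2 idle radical -> ended radicals; crystals <-> by-product; 2 second chain carrier -> ended chains; substrate + by-product <-> idle adduct; substrate + second chain carrier -> by-product + first chain carrier; transfer agent + first chain carrier -> side product + idle radical; substrate + initiating radical -> capped initiator + first chain carrier; initiator -> 2 initiating radical

2. I pictured two extremes. If transfer agent took each carrier, substrate lost was capped initiator and nothing more: amber's last reading gave an initiator decay constant of 0.0188 min⁻¹, so I reckoned that larch capped 10.3 mM, or 20.7 % of its substrate. If coupling partner took each carrier, the chain ran to the ceiling of 100 %, since c(coupling partner) stood above c(substrate).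

3. Between them I compared the two rates at one moment. Their ratio is ρ·c(coupling partner)/c(transfer agent), where ρ is the selectivity factor, the coupling rate over the transfer rate at equal concentrations. It also gives ν, the target per capped initiator. Amber, with its concentrations taken midway, read ρ = 0.635. So I reckoned that larch started at ν = 1.14, which placed it between the extremes. The ratio drifted up to a midway 1.19, and alder's midway value was 1.85. Multiplying the capped share by 1 + ν gave me 45.3 % for larch and 59.0 % for alder.

4. The forecast said 45.5 % (42 % to 50 %) for larch and 58 % (52 % to 64 %) for alder, and it rises, on these grounds: “Target per capped initiator is about 1.2 and hardly depends on substrate.” Its figure for larch stood above my reckoning and its figure for alder below it.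

5. The flasks gave 45.7 % for larch and 59.2 % for alder: it rises, by 14 percentage points.

    coupling partner + first chain carrier → target + second chain carrier (k = 96000 M⁻¹ min⁻¹)
    2 idle radical → ended radicals (k = 2.00 × 10⁸ M⁻¹ s⁻¹)
    crystals ⇌ by-product, rate k3*(cs3 - [by-product]) while solid is left; crystals form when [by-product] > cs3 (solubility = 1.40 mM, k = 0.690 min⁻¹)
    2 second chain carrier → ended chains (k = 5.10 × 10⁷ M⁻¹ s⁻¹)
    substrate + by-product ⇌ idle adduct, settled at all times (K = 7.70 M⁻¹)
    substrate + second chain carrier → by-product + first chain carrier (k = 3.30 × 10⁵ M⁻¹ s⁻¹)
    transfer agent + first chain carrier → side product + idle radical (kL = 1.50 × 10⁵ M⁻¹ min⁻¹)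
    substrate + initiating radical → capped initiator + first chain carrier (k = 79000 M⁻¹ s⁻¹)
    initiator → 2 initiating radical (k = 0.0180 min⁻¹)

6. In larch, just after the start, the first chain carrier went to coupling partner 1.2 times as fast as to transfer agent, and at the asked time larch held target over side product at 1.20, beside my midway ν of 1.19. For a neighbour of larch charged from the start with 0.36 M of coupling partner, ρ gave ν = 4.76, which asked for 119 % of the substrate charged, above the ceiling. That flask reached 100 % reacted, with 0 % of its substrate left.

Readings and results stem from a simulated flask with made-up constants; scatter was added.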